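**Plan**

- Cuts: C4–O (late γ-oxidation); ring bonds C5–C6 and C2=C3 (annulation of a C3–C28 enal with allyl acetoacetate); C3=C4 (cross-metathesis); C12–C13 (aldol); C5–C7, C14–C15, C17–C18 and C28–aryl (organocopper couplings).
- Enabling feature: with the ring numbered C1 (C=O) to C6 and the chain C7–C28, the only ring is a cyclohex-2-enone. Its C3–C4–C5 unit is an enal with the chain on the β-carbon C5, and C1, C2, C6 are the ketone, methyl and methylene carbons of an acetoacetate.
- Forward: the C13–C28 ketone (six steps) and the C4–C12 dioxane aldehyde (two steps) are joined by a boron aldol, reduced, protected and extended to the enal. The carbocycle is then closed, C6 is decarboxylated, C4 is hydroxylated and all protecting groups are removed.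
- Stereochemistry: C8 and C10 from a commercial (4R,6S)-dioxane; C16 from (R)-epichlorohydrin; C12 by 1,5-anti induction in the aldol; C14 by chelate-controlled syn reduction; C5 by the (S)-diarylprolinol silyl ether; C4 by peracid attack anti to the C5 chain.

Key step: step 15

Assumption: atom numbers are those of the target throughout, and the statin-type dioxane 13 is taken as the commercially supplied single (4R,6S) enantiomer.

Step 1
Reactants: 1 11-bromoundecan-1-ol; 2 phenylmagnesium bromide
Product: 3 11-phenylundecan-1-ol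
Conditions: PhMgBr (2.5 equiv), Li2CuCl4 (3 mol %), THF, −10 °C → rt
Reagents that add atoms: none
Why: Copper-catalysed Grignard cross-coupling (Kochi type) displaces the primary bromide after the first equivalent of Grignard reagent has capped the hydroxyl as its magnesium alkoxide.

Step 2
Reactants: 3 11-phenylundecan-1-ol
Product: 4 (11-bromoundecyl)benzene
Conditions: CBr4, PPh3, CH2Cl2, 0 °C
Reagents that add atoms: carbon tetrabromide, BrC(Br)(Br)Br
Why: Appel reaction; the oxyphosphonium ion of the primary alcohol is displaced by bromide.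

Step 3
Reactants: 4 (11-bromoundecyl)benzene; 5 (R)-epichlorohydrin
Product: 8 (2R)-2-(12-phenyldodecyl)oxirane, via Grignard reagent 6 (not isolated), via chlorohydrin 7 (not isolated)
Conditions: Mg, THF, 40 °C; CuI (10 mol %), 5, −40 → 0 °C; then NaOH (aq.), Et2O, rt
Reagents that add atoms: none
Why: Copper-catalysed Grignard opening of the epoxide at its CH2 terminus (C17) leaves the C16–O bond untouched, and base then closes chlorohydrin 7 onto C15, so C16 keeps the configuration supplied by 5.

Step 4
Reactants: 8 (2R)-2-(12-phenyldodecyl)oxirane; 9 prop-1-en-2-ylmagnesium bromide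
Product: 10 (4R)-2-methyl-16-phenylhexadec-1-en-4-ol
Conditions: CH2=C(CH3)MgBr (1.5 equiv), CuI (10 mol %), THF, −30 °C
Reagents that add atoms: none
Why: Copper-catalysed SN2 opening of the terminal epoxide at C15 installs C13/C14 as a masked methyl ketone without touching C16.

Step 5
Reactants: 10 (4R)-2-methyl-16-phenylhexadec-1-en-4-ol
Product: 11 (4R)-4-[(4-methoxybenzyl)oxy]-2-methyl-16-phenylhexadec-1-ene
Conditions: NaH, PMBCl, Bu4NI (cat.), THF/DMF, 0 °C → rt
Reagents that add atoms: 4-methoxybenzyl chloride, COc1ccc(CCl)cc1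
Why: Williamson etherification; the PMB ether is the β-alkoxy group needed to steer the aldol of step 9.

Step 6
Reactants: 11 (4R)-4-[(4-methoxybenzyl)oxy]-2-methyl-16-phenylhexadec-1-ene
Product: 12 (4R)-4-[(4-methoxybenzyl)oxy]-16-phenylhexadecan-2-one
Conditions: OsO4 (2 mol %), NaIO4 (4 equiv), 2,6-lutidine, dioxane/H2O 3:1, rt
Reagents that add atoms: osmium tetroxide, O=[Os](=O)(=O)=O, turned over by sodium periodate, [Na+].[O-]I(=O)(=O)=O
Why: Lemieux–Johnson cleavage of the 1,1-disubstituted alkene gives the methyl ketone and spares the electron-rich PMB ring.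

Step 7
Reactants: 13 tert-butyl 2-[(4R,6S)-6-(hydroxymethyl)-2,2-dimethyl-1,3-dioxan-4-yl]acetate; 14 vinylmagnesium bromide
Product: 16 tert-butyl 2-[(4R,6R)-2,2-dimethyl-6-(prop-2-en-1-yl)-1,3-dioxan-4-yl]acetate, via triflate 15 (not isolated)
Conditions: Tf2O, 2,6-lutidine, CH2Cl2, −78 °C; then CH2=CHMgBr, CuBr·SMe2 (10 mol %), THF, −40 → 0 °C
Reagents that add atoms: none
Why: Copper-catalysed SN2 coupling of a primary triflate with a vinyl Grignard reagent forms C5–C7; the stereocentres C8 and C10 are not involved and the hindered tert-butyl ester survives at low temperature.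

Step 8
Reactants: 16 tert-butyl 2-[(4R,6R)-2,2-dimethyl-6-(prop-2-en-1-yl)-1,3-dioxan-4-yl]acetate
Product: 17 2-[(4R,6R)-2,2-dimethyl-6-(prop-2-en-1-yl)-1,3-dioxan-4-yl]acetaldehyde
Conditions: i-Bu2AlH (1.1 equiv), toluene, −78 °C; potassium sodium tartrate (aq.)
Reagents that add atoms: none
Why: Partial ester reduction; the aluminium hemiacetal of the tert-butyl ester is stable at −78 °C and releases the aldehyde only on work-up.

Step 9
Reactants: 12 (4R)-4-[(4-methoxybenzyl)oxy]-16-phenylhexadecan-2-one; 17 2-[(4R,6R)-2,2-dimethyl-6-(prop-2-en-1-yl)-1,3-dioxan-4-yl]acetaldehyde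
Product: 19 C4–C28 β-hydroxy ketone (C8/C10 acetonide; C12–OH; C14 ketone; C16–OPMB; C8 C10 C12 C16 configured as in 34), via boron enolate 18 (not isolated)
Conditions: (c-C6H11)2BCl, Et3N, Et2O, −78 → 0 °C; 17, −78 °C; then MeOH, pH 7 buffer, H2O2, 0 °C
Reagents that add atoms: none
Why: Boron-mediated aldol reaction of a β-alkoxy methyl ketone; in the cyclic transition state the C16 PMB ether directs the enolate face (1,5-anti induction), so the new C12 carbinol should form anti to C16–O, and the β-oxygen of the aldehyde has little say.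

Step 10
Reactants: 19 C4–C28 β-hydroxy ketone
Product: 20 C4–C28 12,14-syn diol (C16–OPMB; C8/C10 acetonide; stereocentres as in 34)
Conditions: Et2BOMe, NaBH4, THF/MeOH 4:1, −78 °C; then H2O2, NaOH (aq.), 0 °C
Reagents that add atoms: none
Why: Narasaka–Prasad reduction; the C12 alkoxide and the C14 ketone are held in a six-membered boron chelate and external hydride adds axially, giving the 12,14-syn diol and thereby the 14,16-anti relationship.

Step 11
Reactants: 20 C4–C28 12,14-syn diol
Product: 21 C4–C28 bis-acetonide PMB ether (isopropylidene acetals on C8/C10 and C12/C14; C16–OPMB)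
Conditions: Me2C(OMe)2, PPTS (cat.), CH2Cl2, rt
Reagents that add atoms: 2,2-dimethoxypropane, COC(C)(C)OC
Why: Acid-catalysed transacetalisation; the syn-1,3-diol closes to a chair dioxane with both substituents equatorial.

Step 12
Reactants: 21 C4–C28 bis-acetonide PMB ether
Product: 22 C4–C28 bis-acetonide C16 alcohol
Conditions: DDQ, CH2Cl2/pH 7 buffer 10:1, 0 °C
Reagents that add atoms: none
Why: Oxidative cleavage of the PMB ether by hydride abstraction and hydrolysis of the oxocarbenium ion; acetonides and the terminal alkene are inert, and the ether is removed here because DDQ would not be tolerated by the later β-keto ester.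

Step 13
Reactants: 22 C4–C28 bis-acetonide C16 alcohol
Product: 23 C4–C28 terminal alkene (bis-acetonide; C16–OTBS)
Conditions: TBSCl, imidazole, DMF, 40 °C
Reagents that add atoms: tert-butyldimethylsilyl chloride, CC(C)(C)[Si](C)(C)Cl
Why: Standard silylation of an unhindered secondary alcohol; the silyl ether falls in the same final acid step as the acetonides.

Step 14
Reactants: 23 C4–C28 terminal alkene; 24 acrolein
Product: 25 (E)-enal C3–C28 (bis-acetonide; C16–OTBS)
Conditions: second-generation Hoveyda–Grubbs catalyst (5 mol %), acrolein (5 equiv), CH2Cl2, 40 °C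
Reagents that add atoms: none
Why: Olefin cross-metathesis of a terminal alkene with an electron-poor partner that does not homodimerise; the (E)-enal is the thermodynamic product.

Step 15
Reactants: 25 (E)-enal C3–C28; 26 allyl acetoacetate
Product: 29 allyl 2-oxocyclohex-3-ene-1-carboxylate bearing the protected chain at ring C5 (C5 as in 34; ester trans), via Michael adduct 27 (not isolated), via cyclic ketol 28 (not isolated)
Conditions: (S)-2-{bis[3,5-bis(trifluoromethyl)phenyl][(trimethylsilyl)oxy]methyl}pyrrolidine (10 mol %), PhCO2H (10 mol %), toluene, rt; then piperidine/AcOH (20 mol % each), 4 Å MS, 40 °C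
Reagents that add atoms: none
Why: The amine condenses with 25 to an (E)-iminium ion whose Si face at C5 is covered by the diaryl(silyloxy)methyl group, so the enol of 26 adds to the Re face, forms C5–C6 and sets C5; hydrolysis releases aldehyde 27 and the catalyst. Piperidinium acetate then drives the intramolecular aldol of the methyl ketone carbon C2 onto the aldehyde C3, a 6-(enolendo)-exo-trig closure that forms the only carbocycle, and ketol 28 dehydrates to the conjugated C2=C3 bond. The closest known reaction type is the diarylprolinol silyl ether-catalysed Michael addition of β-keto esters to enals followed by aldol condensation to 5-substituted cyclohex-2-enones. C5 is under catalyst control because the nearest resident stereocentre (C8) is three atoms away, whereas C6 is epimerisable and should settle trans to the chain. The step needs conjugate rather than carbonyl addition, which iminium activation provides, and ring closure through C2, which is forced because closure through C6 would give a four-membered ring. The amine-salt second stage replaces the strong-acid finish usually used for this annulation so that both acetonides and the silyl ether survive.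

Step 16
Reactants: 29 allyl 2-oxocyclohex-3-ene-1-carboxylate bearing the protected chain
Product: 31 5-substituted cyclohex-2-en-1-one (protected chain; C5 as in 34), via keto acid 30 (not isolated)
Conditions: Pd(PPh3)4 (5 mol %), morpholine (5 equiv), THF, rt
Reagents that add atoms: none
Why: Tsuji-type deallylation; zerovalent palladium ionises the allyl ester, morpholine captures the allyl fragment and the free β-keto acid 30 loses CO2 at room temperature under neutral conditions, leaving C5 untouched.

Step 17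
Reactants: 31 5-substituted cyclohex-2-en-1-one
Product: 33 protected (4R,5S)-4-hydroxy-5-substituted cyclohex-2-en-1-one, via silyl dienol ether 32 (not isolated)
Conditions: MeMgBr (1.3 equiv), FeCl3 (5 mol %), Et2O, −20 °C; TMSCl, Et3N, −20 °C → rt; then mCPBA (1.05 equiv), NaHCO3, CH2Cl2, −20 °C; citric acid, MeOH, 0 °C
Reagents that add atoms: 3-chloroperoxybenzoic acid, OOC(=O)c1cccc(Cl)c1
Why: Amide or amine bases would enolise toward C6, so the Kharasch reagent is used to deprotonate C4 and give the linear (thermodynamic) dienolate, trapped as the 1-silyloxy-1,3-diene 32; the peracid then attacks C4 of this diene (vinylogous Rubottom oxidation) on the face anti to the C5 side chain, which sets the 4,5-trans relationship.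

Step 18
Reactants: 33 protected (4R,5S)-4-hydroxy-5-substituted cyclohex-2-en-1-one
Product: 34 (4R,5S)-4-hydroxy-5-[(2R,4R,6S,8S,10R)-2,4,6,8,10-pentahydroxy-22-phenyldocosyl]cyclohex-2-en-1-one
Conditions: HCl (1 M aq.), THF, 0 °C → rt
Reagents that add atoms: none
Why: Acid-catalysed hydrolysis of both isopropylidene acetals and of the silyl ether; no stereocentre is touched and dilute acid at or below room temperature should leave the γ-hydroxy enone intact.

**Compound list**

1 | 11-bromoundecan-1-ol | OCCCCCCCCCCCBr | starting material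
2 | phenylmagnesium bromide | Br[Mg]c1ccccc1 | starting material
3 | 11-phenylundecan-1-ol | OCCCCCCCCCCCc1ccccc1 | intermediate
4 | (11-bromoundecyl)benzene | BrCCCCCCCCCCCc1ccccc1 | intermediate
5 | (R)-epichlorohydrin | ClC[C@H]1CO1 | starting material
6 | (11-phenylundecyl)magnesium bromide | Br[Mg]CCCCCCCCCCCc1ccccc1 | intermediate (not isolated)
7 | (2R)-1-chloro-14-phenyltetradecan-2-ol | ClC[C@H](O)CCCCCCCCCCCCc1ccccc1 | intermediate (not isolated)
8 | (2R)-2-(12-phenyldodecyl)oxirane | C1O[C@@H]1CCCCCCCCCCCCc2ccccc2 | intermediate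
9 | prop-1-en-2-ylmagnesium bromide | CC(=C)[Mg]Br | starting material
10 | (4R)-2-methyl-16-phenylhexadec-1-en-4-ol | C=C(C)C[C@H](O)CCCCCCCCCCCCc1ccccc1 | intermediate
11 | (4R)-4-[(4-methoxybenzyl)oxy]-2-methyl-16-phenylhexadec-1-ene | C=C(C)C[C@H](OCc1ccc(OC)cc1)CCCCCCCCCCCCc2ccccc2 | intermediate
12 | (4R)-4-[(4-methoxybenzyl)oxy]-16-phenylhexadecan-2-one (C13–C28) | CC(=O)C[C@H](OCc1ccc(OC)cc1)CCCCCCCCCCCCc2ccccc2 | intermediate
13 | tert-butyl 2-[(4R,6S)-6-(hydroxymethyl)-2,2-dimethyl-1,3-dioxan-4-yl]acetate | OC[C@@H]1C[C@H](CC(=O)OC(C)(C)C)OC(C)(C)O1 | starting material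
14 | vinylmagnesium bromide | C=C[Mg]Br | starting material
15 | tert-butyl 2-[(4R,6S)-2,2-dimethyl-6-({[(trifluoromethyl)sulfonyl]oxy}methyl)-1,3-dioxan-4-yl]acetate | FC(F)(F)S(=O)(=O)OC[C@@H]1C[C@H](CC(=O)OC(C)(C)C)OC(C)(C)O1 | intermediate (not isolated)
16 | tert-butyl 2-[(4R,6R)-2,2-dimethyl-6-(prop-2-en-1-yl)-1,3-dioxan-4-yl]acetate | C=CC[C@@H]1C[C@H](CC(=O)OC(C)(C)C)OC(C)(C)O1 | intermediate
17 | 2-[(4R,6R)-2,2-dimethyl-6-(prop-2-en-1-yl)-1,3-dioxan-4-yl]acetaldehyde (C4–C12) | C=CC[C@@H]1C[C@H](CC=O)OC(C)(C)O1 | intermediate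
18 | dicyclohexylboron enolate of 12 | C=C(OB(C1CCCCC1)C2CCCCC2)C[C@H](OCc3ccc(OC)cc3)CCCCCCCCCCCCc4ccccc4 | intermediate (not isolated)
19 | C4–C28 β-hydroxy ketone (C12–OH, C14=O, C16–OPMB, C8/C10 acetonide) | C=CC[C@@H]1C[C@H](C[C@@H](O)CC(=O)C[C@H](OCc2ccc(OC)cc2)CCCCCCCCCCCCc3ccccc3)OC(C)(C)O1 | intermediate
20 | C4–C28 12,14-syn diol (C16–OPMB, C8/C10 acetonide) | C=CC[C@@H]1C[C@H](C[C@@H](O)C[C@@H](O)C[C@H](OCc2ccc(OC)cc2)CCCCCCCCCCCCc3ccccc3)OC(C)(C)O1 | intermediate
21 | C4–C28 bis-acetonide PMB ether | C=CC[C@@H]1C[C@H](C[C@@H]2C[C@H](C[C@H](OCc3ccc(OC)cc3)CCCCCCCCCCCCc4ccccc4)OC(C)(C)O2)OC(C)(C)O1 | intermediate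
22 | C4–C28 bis-acetonide C16 alcohol | C=CC[C@@H]1C[C@H](C[C@@H]2C[C@H](C[C@H](O)CCCCCCCCCCCCc3ccccc3)OC(C)(C)O2)OC(C)(C)O1 | intermediate
23 | C4–C28 terminal alkene (bis-acetonide, C16–OTBS) | C=CC[C@@H]1C[C@H](C[C@@H]2C[C@H](C[C@H](O[Si](C)(C)C(C)(C)C)CCCCCCCCCCCCc3ccccc3)OC(C)(C)O2)OC(C)(C)O1 | intermediate
24 | acrolein | C=CC=O | starting material
25 | (E)-enal C3–C28 (bis-acetonide, C16–OTBS) | O=C/C=C/C[C@@H]1C[C@H](C[C@@H]2C[C@H](C[C@H](O[Si](C)(C)C(C)(C)C)CCCCCCCCCCCCc3ccccc3)OC(C)(C)O2)OC(C)(C)O1 | intermediate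
26 | allyl acetoacetate | CC(=O)CC(=O)OCC=C | starting material
27 | Michael adduct: allyl 2-acetyl-5-oxopentanoate with the protected chain at C3 (ring C5 set; C6 epimers) | O=CC[C@@H](C[C@@H]1C[C@H](C[C@@H]2C[C@H](C[C@H](O[Si](C)(C)C(C)(C)C)CCCCCCCCCCCCc3ccccc3)OC(C)(C)O2)OC(C)(C)O1)C(C(C)=O)C(=O)OCC=C | intermediate (not isolated)
28 | cyclic ketol: allyl 4-hydroxy-2-oxocyclohexane-1-carboxylate with the protected chain at ring C5 (C3 and C6 epimers) | O=C1CC(O)C[C@@H](C[C@@H]2C[C@H](C[C@@H]3C[C@H](C[C@H](O[Si](C)(C)C(C)(C)C)CCCCCCCCCCCCc4ccccc4)OC(C)(C)O3)OC(C)(C)O2)C1C(=O)OCC=C | intermediate (not isolated)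
29 | allyl 2-oxocyclohex-3-ene-1-carboxylate with the protected chain at ring C5, ester trans | O=C1C=CC[C@@H](C[C@@H]2C[C@H](C[C@@H]3C[C@H](C[C@H](O[Si](C)(C)C(C)(C)C)CCCCCCCCCCCCc4ccccc4)OC(C)(C)O3)OC(C)(C)O2)[C@@H]1C(=O)OCC=C | intermediate
30 | 2-oxocyclohex-3-ene-1-carboxylic acid with the protected chain at ring C5 | O=C1C=CC[C@@H](C[C@@H]2C[C@H](C[C@@H]3C[C@H](C[C@H](O[Si](C)(C)C(C)(C)C)CCCCCCCCCCCCc4ccccc4)OC(C)(C)O3)OC(C)(C)O2)[C@@H]1C(=O)O | intermediate (not isolated)
31 | 5-substituted cyclohex-2-en-1-one (protected chain) | O=C1C=CC[C@@H](C[C@@H]2C[C@H](C[C@@H]3C[C@H](C[C@H](O[Si](C)(C)C(C)(C)C)CCCCCCCCCCCCc4ccccc4)OC(C)(C)O3)OC(C)(C)O2)C1 | intermediate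
32 | 1-(trimethylsilyloxy)cyclohexa-1,3-diene with the protected chain at C5 | C[Si](C)(C)OC1=CC=C[C@@H](C[C@@H]2C[C@H](C[C@@H]3C[C@H](C[C@H](O[Si](C)(C)C(C)(C)C)CCCCCCCCCCCCc4ccccc4)OC(C)(C)O3)OC(C)(C)O2)C1 | intermediate (not isolated)
33 | protected (4R,5S)-4-hydroxy-5-substituted cyclohex-2-en-1-one (bis-acetonide, C16–OTBS) | O=C1C=C[C@H](O)[C@@H](C[C@@H]2C[C@H](C[C@@H]3C[C@H](C[C@H](O[Si](C)(C)C(C)(C)C)CCCCCCCCCCCCc4ccccc4)OC(C)(C)O3)OC(C)(C)O2)C1 | intermediate
34 | (4R,5S)-4-hydroxy-5-[(2R,4R,6S,8S,10R)-2,4,6,8,10-pentahydroxy-22-phenyldocosyl]cyclohex-2-en-1-one | O=C1C=C[C@H](O)[C@@H](C[C@@H](O)C[C@@H](O)C[C@@H](O)C[C@@H](O)C[C@H](O)CCCCCCCCCCCCc2ccccc2)C1 | target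

**Step count and risks**

Total steps: 18. Longest linear sequence: 16 steps (1 → 12 by steps 1–6, then steps 9–18); the dioxane branch contributes steps 7–8.

Steps most likely to fail:

Step 15. The Michael adduct may rest as its cyclic hemiacetal and close slowly, and a long amine-salt stage could erode C5 by retro-Michael reaction or hydrolyse the allyl ester. Fallback, setting out from 25: the aldol condensation is replaced by an intramolecular Wittig olefination. Commercial ethyl 3-oxo-4-(triphenyl-λ5-phosphanylidene)butanoate is transesterified with allyl alcohol (toluene, reflux, DMAP cat.) to allyl 3-oxo-4-(triphenyl-λ5-phosphanylidene)butanoate F1. Under the same amine catalyst with LiClO4 and DABCO in CHCl3, F1 adds through its methylene carbon to 25 and gives the adduct phosphorane F2. The ylide carbon of F2 then condenses with the aldehyde at room temperature and the route is rejoined at 29, with no acid or base stage.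

Step 17. The Grignard reagent may add to the carbonyl, part of the enolisation may go toward C6, or the peracid may approach syn to the side chain. Fallback, setting out from 31: deconjugation and epoxidation. KOC(CH3)3 in (CH3)3COH/THF equilibrates the enone to the linear potassium dienolate; an inverse quench into cold aqueous acetic acid protonates C2 and gives the β,γ-unsaturated ketone F3. mCPBA epoxidises the isolated C3=C4 bond anti to the chain to give the 3,4-epoxy ketone F4, and Et3N opens it by β-elimination, returning the route at 33.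

Step 14. Acrolein may polymerise and consume the catalyst, the dioxane oxygens may chelate ruthenium, or the terminal double bond may migrate before metathesis. Fallback, setting out from 23: oxidative cleavage (OsO4 cat., NaIO4, 2,6-lutidine, dioxane/H2O) gives the C5 aldehyde F5. Wittig olefination of F5 with (triphenyl-λ5-phosphanylidene)acetaldehyde (toluene, 80 °C) gives the (E)-enal and rejoins the route at 25.

**Further compounds**

F1 | step 15 | allyl 3-oxo-4-(triphenyl-λ5-phosphanylidene)butanoate | C=CCOC(=O)CC(=O)C=P(c1ccccc1)(c1ccccc1)c1ccccc1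
F2 | step 15 | adduct phosphorane: allyl 5-oxo-2-[(triphenyl-λ5-phosphanylidene)acetyl]pentanoate with the protected chain at C3 | O=CC[C@@H](C[C@@H]1C[C@H](C[C@@H]2C[C@H](C[C@H](O[Si](C)(C)C(C)(C)C)CCCCCCCCCCCCc3ccccc3)OC(C)(C)O2)OC(C)(C)O1)C(C(=O)C=P(c4ccccc4)(c5ccccc5)c6ccccc6)C(=O)OCC=C
F3 | step 17 | β,γ-unsaturated ketone: 5-substituted cyclohex-3-en-1-one (protected chain) | O=C1CC=C[C@@H](C[C@@H]2C[C@H](C[C@@H]3C[C@H](C[C@H](O[Si](C)(C)C(C)(C)C)CCCCCCCCCCCCc4ccccc4)OC(C)(C)O3)OC(C)(C)O2)C1
F4 | step 17 | 3,4-epoxy ketone, oxygen anti to the chain (protected chain) | O=C1C[C@@H]2O[C@@H]2[C@@H](C[C@@H]3C[C@H](C[C@@H]4C[C@H](C[C@H](O[Si](C)(C)C(C)(C)C)CCCCCCCCCCCCc5ccccc5)OC(C)(C)O4)OC(C)(C)O3)C1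
F5 | step 14 | C5 aldehyde (bis-acetonide, C16–OTBS) | O=CC[C@@H]1C[C@H](C[C@@H]2C[C@H](C[C@H](O[Si](C)(C)C(C)(C)C)CCCCCCCCCCCCc3ccccc3)OC(C)(C)O2)OC(C)(C)O1
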